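(The numbers in the tables come from a simulation with made-up constants, and the scatter is random.)

| setting | north | east | west | ash | birch | oak | elm |
|---|---|---|---|---|---|---|---|
| solid substrate | 6.7 mM | 15 mM | 10 mM | 10 mM | 10 mM | 10 mM | 10 mM |
| free enzyme | 0.01 mol% | 0.01 mol% | 0.015 mol% | 0.01 mol% | 0.01 mol% | 0.01 mol% | 0.01 mol% |
| temperature | −5 °C | 20 °C | −5 °C | 40 °C |  | 0 °C | 20 °C |
| remark | run made earlier | run made earlier | run made earlier |  | at 0 °C until 1.0 min, from then on at 40 °C |  |  |
| time |  |  |  | 2.0 min | 2.0 min | 2.0 min | 2.0 min |

| run | time / min | product / % |
|---|---|---|
| north | 1.50 | 7 |
| north | 2.00 | 5 |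
| north | 3.00 | 10 |
| north | 4.00 | 15 |
| north | 6.00 | 24 |
| north | 10.0 | 41 |
| north | 15.0 | 62 |
| east | 0.667 | 3 |
| east | 1.33 | 10 |
| east | 2.00 | 17 |
| east | 2.50 | 25 |
| east | 4.00 | 39 |
| west | 3.00 | 14 |
| west | 6.00 | 34 |
| west | 10.0 | 55 |
| west | 12.0 | 67 |
| west | 15.0 | 85 |

(readings scatter by 1.5 percentage points)

- as a solid, counted per litre of solution: solid substrate
- at the start none of the solid substrate is in solution
- what has only dissolved of solid substrate counts as not reacted

* which flask leads in amount of product, in percent of the solid substrate charged ("all alike" within 1.5 percentage points) (ash / birch / oak / elm / all alike)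
* how much product is there at the end, in percent of the solid substrate charged: ash
* how much product is there at the end, in percent of the solid substrate charged: birch
* how much product is there at the end, in percent of the solid substrate charged: oak
* how much product is there at the end, in percent of the solid substrate charged: elm

Product, as a share of the solid substrate charged, climbs close to a straight line in the north, east and west runs, in west as far as 85%, so these readings can be reckoned from two times. The north run has 23.1 min as its clearing time, the time its straight part would need to turn the whole charge into product. The east run, at 20 °C, reads 9.21 min. The west run reads 16.9 min, shorter than north by a factor of 1.37 for a loading factor of 1.50, although c(solid substrate) differs, 6.7 mM against 10 mM. These two runs differ in both settings, so their ratio does not separate the two; the reckoning here assumes clearing time inverse to loading, with no term for the solid charge.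

The second time is the working time: the run time minus the lag (induction period). The east line, as read, reaches zero at 0.409 min. In this reckoning product share is working time over clearing time, and the lag read in east is used for ash, birch, oak and elm.

Taking a constant factor per degree between north and east gives 19.2 min at 0 °C. It also gives 4.41 min at 40 °C, an extrapolation beyond the readings. This reckoning gives ash 36.0%, elm 17.3% and oak 8.28%. Birch, with its two temperatures, gets 25.7%. Ash leads.

The forecast names ash too, with 37% for ash, 24% for birch, 8% for oak and 17% for elm, holding that “the rate does not depend on how much solid remains”; its birch lies below the value here.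

The flask gives 36.4% in ash, 28.9% in birch, 7.49% in oak and 18.9% in elm, so ash leads.

    free enzyme → unfolded enzyme (k = 5.20 × 10⁻⁵ /s, Ea = 206 kJ/mol)
    starting material + free enzyme → product + free enzyme, rate k2*[starting material]*[free enzyme]/(1 + ([starting material]/Km2) + ([starting material]/Ksi2)^2) (7.70 mM, 6.70 mM, k = 29000 /M/s, Ea = 34.0 kJ/mol)
    solid substrate ⇌ starting material, rate k3*(cs3 - [starting material]) while solid is left; crystals form when [starting material] > cs3 (solubility = 5.00 mM, k = 0.0120 /s)
    (constants at 40 °C)

The clearing time reckoned for 40 °C gives birch 23 percentage points in its hot minute, but birch adds 26 points. Birch enters that minute with 23.6% as dissolved starting material, where ash holds 14.7% at 1.00 min. For the neighbour of oak with 0.025 mol% of free enzyme, the reckoning puts the clearing time at 7.68 min, which gives 20.7%. That computed neighbour holds 17.3% of product.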